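## Retrosynthetic overview

1. The target is the (1S,5S)-diol with cis hydroxyls (ring atoms: C1 = CH–OH, C2=C3, C4, C5 = carbinol carbon with the chain, C6). It is traced back to its acetonide, a 3,3-dimethyl-2,4-dioxabicyclo[3.3.1]non-6-ene, so only a ketal is removed at the end.
2. Key disconnection C1–C2: the bridged ketal comes from a monocyclic 4-acetoxy-2,2-dimethyl-1,3-dioxane with a (Z)-3-(trimethylsilyl)allyl arm (C4–C3=C2–Si) on C5. The enabling feature is the syn-1,3 array O–C1–C6–C5–O, which one ketal carbon closes to a 1,3-dioxane; C1 is then the acetal (cation) carbon, and C2, para to C5 in the future carbocycle, can reach it only as a diaxial bridge, hence cis. SiMe3 on C2, the acetate and higher oxidation level at C1, and the ketal ring are all temporary.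
3. Dioxane ⇒ β-hydroxy acid ⇒ 1,3-diol ⇒ (2S,3S)-2,3-epoxy alcohol (hydride opening at C6). C5, a carbinol flanked by three CH2 groups, is set by Sharpless epoxidation of an (E)-trisubstituted allylic alcohol, that is by alkene geometry plus face selection.
4. Allylic alcohol ⇒ (Z)-3-iodoalkenol (hydroalumination–iodination of a skipped diynol made from propargyl alcohol) plus the C16 alkylzinc (Negishi coupling); the chain (Z)-alkene comes from alkyne semi-hydrogenation.
5. Ring order: temporary 1,3-dioxane (step 10), then the cyclohexene (step 12), then removal of the dioxane (step 13); the phenyl ring is purchased.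

Key step: step 12

Assumption: the purchased building blocks are 5-phenylpent-1-yne, 1,11-dibromoundecane, prop-2-yn-1-ol and 3-bromo-1-(trimethylsilyl)prop-1-yne; the ring numbering C1–C6 given above is used for all intermediates.

## Route

Step 1
Reactants: 1 5-phenylpent-1-yne; 2 1,11-dibromoundecane
Product: 4 (16-bromohexadec-4-yn-1-yl)benzene, via lithium acetylide 3 (not isolated)
Conditions: n-BuLi, THF, −78 °C; then 2 (3 equiv), DMPU, −78 °C → rt
Reagents that add atoms: none
Why: SN2 alkylation of a lithium acetylide by a primary bromide, in which the excess of recoverable dibromide should keep the second alkylation down.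

Step 2
Reactants: 4 (16-bromohexadec-4-yn-1-yl)benzene
Product: 5 [(4Z)-16-bromohexadec-4-en-1-yl]benzene
Conditions: H2 (1 atm), Pd on CaCO3 poisoned with Pb(OAc)2, quinoline, hexane, rt
Reagents that add atoms: none
Why: Lindlar semi-hydrogenation delivers both hydrogens to one face of the alkyne on the metal surface and should stop at the (Z)-alkene without touching the primary bromide.

Step 3
Reactants: 6 prop-2-yn-1-ol; 7 3-bromo-1-(trimethylsilyl)prop-1-yne
Product: 8 6-(trimethylsilyl)hexa-2,5-diyn-1-ol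
Conditions: CuI, NaI, K2CO3, DMF, rt
Reagents that add atoms: none
Why: copper acetylide substitution of a propargylic bromide (skipped-diyne synthesis), in which the silyl group blocks the second alkyne terminus and the aprotic carbonate base should leave the C–Si bond intact.

Step 4
Reactants: 8 6-(trimethylsilyl)hexa-2,5-diyn-1-ol
Product: 10 (2Z)-3-iodo-6-(trimethylsilyl)hex-2-en-5-yn-1-ol, via cyclic vinylalanate 9 (not isolated)
Conditions: NaAlH2(OCH2CH2OCH3)2, THF, 0 °C; then I2, THF, −78 → 0 °C
Reagents that add atoms: iodine, II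
Why: hydroxyl-directed trans-hydroalumination of the propargylic alkyne (hydride to C2, aluminium to C3 in a five-membered alanate) and iodinolysis with retention should give the (Z)-3-iodoalkenol, while the silylalkyne, which has no directing group, should stay.

Step 5
Reactants: 5 [(4Z)-16-bromohexadec-4-en-1-yl]benzene; 10 (2Z)-3-iodo-6-(trimethylsilyl)hex-2-en-5-yn-1-ol
Product: 12 (2E,15Z)-19-phenyl-3-[3-(trimethylsilyl)prop-2-yn-1-yl]nonadeca-2,15-dien-1-ol, via alkylzinc bromide 11 (not isolated)
Conditions: 5, Zn dust, LiCl, THF, 50 °C; then 10, Pd(OAc)2 (2 mol %), 2-dicyclohexylphosphino-2′,6′-dimethoxybiphenyl (4 mol %), THF, rt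
Reagents that add atoms: none
Why: Negishi sp3–sp2 cross-coupling should proceed with retention of alkene geometry, so the chain ends up cis to CH2OH, and alkylzinc halides are protonated only slowly by alcohols, so the hydroxyl needs no protection.

Step 6
Reactants: 12 (2E,15Z)-19-phenyl-3-[3-(trimethylsilyl)prop-2-yn-1-yl]nonadeca-2,15-dien-1-ol
Product: 13 {(2S,3S)-3-[(12Z)-16-phenylhexadec-12-en-1-yl]-3-[3-(trimethylsilyl)prop-2-yn-1-yl]oxiran-2-yl}methanol
Conditions: Ti(OiPr)4 (10 mol %), L-(+)-diethyl tartrate (12 mol %), t-BuOOH, 4 Å molecular sieves, CH2Cl2, −20 °C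
Reagents that add atoms: tert-butyl hydroperoxide, CC(C)(C)OO
Why: Sharpless asymmetric epoxidation with L-(+)-tartrate should convert an (E)-3,3-disubstituted allylic alcohol of the geraniol type into the (2S,3S)-epoxide, so the later C5 centre is fixed by alkene geometry plus face selection without any need to tell three CH2 groups apart, and the chain alkene and the alkyne, which lack an allylic hydroxyl, should not react.

Step 7
Reactants: 13 {(2S,3S)-3-[(12Z)-16-phenylhexadec-12-en-1-yl]-3-[3-(trimethylsilyl)prop-2-yn-1-yl]oxiran-2-yl}methanol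
Product: 14 (3S,15Z)-19-phenyl-3-[3-(trimethylsilyl)prop-2-yn-1-yl]nonadec-15-ene-1,3-diol
Conditions: NaAlH2(OCH2CH2OCH3)2, THF, 0 °C → rt
Reagents that add atoms: none
Why: regioselective reductive opening of a 2,3-epoxy alcohol, in which the alkoxyaluminate delivers hydride to the secondary epoxide carbon (C6) to give the 1,3-diol while the C–O bond at the fully substituted carbon is not broken, so C5 keeps its configuration.

Step 8
Reactants: 14 (3S,15Z)-19-phenyl-3-[3-(trimethylsilyl)prop-2-yn-1-yl]nonadec-15-ene-1,3-diol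
Product: 15 (3S,15Z)-19-phenyl-3-[(2Z)-3-(trimethylsilyl)prop-2-en-1-yl]nonadec-15-ene-1,3-diol
Conditions: (i-Bu)2AlH (5 equiv), Et2O, 0 °C → reflux; then aq. potassium sodium tartrate
Reagents that add atoms: none
Why: cis-hydroalumination of a 1-silylalkyne in ether (aluminium to the silyl-bearing carbon) and protonolysis with retention should give the (Z)-vinylsilane, the two hydroxyls being converted only to aluminium alkoxides and the isolated alkene being inert.

Step 9
Reactants: 15 (3S,15Z)-19-phenyl-3-[(2Z)-3-(trimethylsilyl)prop-2-en-1-yl]nonadec-15-ene-1,3-diol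
Product: 17 (3S,15Z)-3-hydroxy-19-phenyl-3-[(2Z)-3-(trimethylsilyl)prop-2-en-1-yl]nonadec-15-enoic acid, via hydroxy aldehyde 16 (not isolated)
Conditions: TEMPO (20 mol %), PhI(OAc)2 (2.5 equiv), MeCN/H2O (1:1), rt
Reagents that add atoms: water, O
Why: nitroxyl-catalysed (oxoammonium) oxidation of the primary alcohol through the aldehyde hydrate to the acid, which the tertiary alcohol cannot undergo and which vinylsilane and alkene should tolerate.

Step 10
Reactants: 17 (3S,15Z)-3-hydroxy-19-phenyl-3-[(2Z)-3-(trimethylsilyl)prop-2-en-1-yl]nonadec-15-enoic acid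
Product: 18 (6S)-2,2-dimethyl-6-[(12Z)-16-phenylhexadec-12-en-1-yl]-6-[(2Z)-3-(trimethylsilyl)prop-2-en-1-yl]-1,3-dioxan-4-one
Conditions: 2-methoxypropene, pyridinium p-toluenesulfonate (cat.), CH2Cl2, 0 °C → rt
Reagents that add atoms: 2-methoxypropene, COC(C)=C
Why: acid-catalysed ketalization, in which the carboxylic acid adds to the enol ether and the tertiary hydroxyl closes the six-membered 1,3-dioxan-4-one with loss of methanol, installing the temporary ring that ties O1 to O5.

Step 11
Reactants: 18 (6S)-2,2-dimethyl-6-[(12Z)-16-phenylhexadec-12-en-1-yl]-6-[(2Z)-3-(trimethylsilyl)prop-2-en-1-yl]-1,3-dioxan-4-one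
Product: 20 (6S)-2,2-dimethyl-6-[(12Z)-16-phenylhexadec-12-en-1-yl]-6-[(2Z)-3-(trimethylsilyl)prop-2-en-1-yl]-1,3-dioxan-4-yl acetate (both C4 epimers), via aluminium hemiacetal 19 (not isolated)
Conditions: (i-Bu)2AlH, CH2Cl2, −78 °C; then pyridine, DMAP, Ac2O, −78 → −20 °C
Reagents that add atoms: acetic anhydride, CC(=O)OC(C)=O
Why: reductive acetylation of a lactone, in which (i-Bu)2AlH adds once at −78 °C and the aluminium hemiacetal is acetylated in situ before it can open, giving the α-acetoxy acetal with C1 at the aldehyde oxidation level.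

Step 12
Reactants: 20 (6S)-2,2-dimethyl-6-[(12Z)-16-phenylhexadec-12-en-1-yl]-6-[(2Z)-3-(trimethylsilyl)prop-2-en-1-yl]-1,3-dioxan-4-yl acetate
Product: 22 (1S,5S)-3,3-dimethyl-1-[(12Z)-16-phenylhexadec-12-en-1-yl]-2,4-dioxabicyclo[3.3.1]non-6-ene, via dioxanylium ion 21 (not isolated)
Conditions: Me3SiOTf (0.2 equiv), 2,6-di-tert-butyl-4-methylpyridine (0.3 equiv), CH2Cl2, −78 → −40 °C; Et3N
Reagents that add atoms: none
Why: Me3SiOTf ionises the anomeric acetate of 20 to the 2,2-dimethyl-1,3-dioxan-4-ylium ion 21; in the half-chair conformer that holds the (Z)-3-silylallyl arm axial on C5, the silyl-bearing carbon C2 attacks C1 along the axial direction, and the β-silyl cation at C3 then loses Me3Si+ to acetate, which regenerates the silyl triflate and leaves the double bond at C2=C3 only. The closest known reaction types are the acetal-initiated cyclization terminated by a (Z)-vinylsilane and the Lewis acid coupling of 4-acetoxy-1,3-dioxanes with π-nucleophiles. The cyclohexene ring closes in a 6-endo-trig mode with respect to the vinylsilane (both alkene carbons become ring atoms, exo with respect to the C1=O+ bond) and is fused to the dioxane as a 2,4-dioxabicyclo[3.3.1]non-6-ene. C1 is the only new stereocentre and is controlled by the ketal bridge: a three-carbon arm can span C1 and C5 of the dioxane only diaxially, so the C1–O and C5–O bonds must end up cis, which with (S)-C5 means (S)-C1. The step needs attack at C2 and not C3, which the β-silicon effect and the (Z) geometry should secure; it needs ionisation at the acetate and not at the ketal or the tertiary C5–O bond, which the better leaving group at −78 °C should secure; and it needs C–C bond formation to outrun protodesilylation, which the hindered pyridine base should secure.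

Step 13
Reactants: 22 (1S,5S)-3,3-dimethyl-1-[(12Z)-16-phenylhexadec-12-en-1-yl]-2,4-dioxabicyclo[3.3.1]non-6-ene
Product: 23 (1S,5S)-5-[(12Z)-16-phenylhexadec-12-en-1-yl]cyclohex-2-ene-1,5-diol
Conditions: pyridinium p-toluenesulfonate (cat.), MeOH, 0 °C → rt
Reagents that add atoms: none
Why: acid-catalysed transketalization to methanol, in which the bridged ketal should open under pyridinium catalysis mild enough not to ionise the allylic C1–O bond.

## Compound list

1 | 5-phenylpent-1-yne | C#CCCCc1ccccc1 | starting material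
2 | 1,11-dibromoundecane | BrCCCCCCCCCCCBr | starting material
3 | lithium 5-phenylpent-1-yn-1-ide | [Li]C#CCCCc1ccccc1 | intermediate
4 | (16-bromohexadec-4-yn-1-yl)benzene | BrCCCCCCCCCCCC#CCCCc1ccccc1 | intermediate
5 | [(4Z)-16-bromohexadec-4-en-1-yl]benzene | BrCCCCCCCCCCC/C=C\CCCc1ccccc1 | intermediate
6 | prop-2-yn-1-ol | C#CCO | starting material
7 | 3-bromo-1-(trimethylsilyl)prop-1-yne | C[Si](C)(C)C#CCBr | starting material
8 | 6-(trimethylsilyl)hexa-2,5-diyn-1-ol | OCC#CCC#C[Si](C)(C)C | intermediate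
9 | sodium 2,2-bis(2-methoxyethoxy)-3-[3-(trimethylsilyl)prop-2-yn-1-yl]-2,5-dihydro-1,2-oxaluminol-2-uide (cyclic vinylalanate) | [Na+].COCCO[Al-]1(OCCOC)OCC=C1CC#C[Si](C)(C)C | intermediate
10 | (2Z)-3-iodo-6-(trimethylsilyl)hex-2-en-5-yn-1-ol | OC/C=C(\I)CC#C[Si](C)(C)C | intermediate
11 | bromo[(12Z)-16-phenylhexadec-12-en-1-yl]zinc | Br[Zn]CCCCCCCCCCC/C=C\CCCc1ccccc1 | intermediate
12 | (2E,15Z)-19-phenyl-3-[3-(trimethylsilyl)prop-2-yn-1-yl]nonadeca-2,15-dien-1-ol | OC/C=C(\CCCCCCCCCCC/C=C\CCCc1ccccc1)CC#C[Si](C)(C)C | intermediate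
13 | {(2S,3S)-3-[(12Z)-16-phenylhexadec-12-en-1-yl]-3-[3-(trimethylsilyl)prop-2-yn-1-yl]oxiran-2-yl}methanol | OC[C@@H]1O[C@@]1(CCCCCCCCCCC/C=C\CCCc2ccccc2)CC#C[Si](C)(C)C | intermediate
14 | (3S,15Z)-19-phenyl-3-[3-(trimethylsilyl)prop-2-yn-1-yl]nonadec-15-ene-1,3-diol | OCC[C@](O)(CCCCCCCCCCC/C=C\CCCc1ccccc1)CC#C[Si](C)(C)C | intermediate
15 | (3S,15Z)-19-phenyl-3-[(2Z)-3-(trimethylsilyl)prop-2-en-1-yl]nonadec-15-ene-1,3-diol | OCC[C@](O)(CCCCCCCCCCC/C=C\CCCc1ccccc1)C/C=C\[Si](C)(C)C | intermediate
16 | (3S,15Z)-3-hydroxy-19-phenyl-3-[(2Z)-3-(trimethylsilyl)prop-2-en-1-yl]nonadec-15-enal | O=CC[C@](O)(CCCCCCCCCCC/C=C\CCCc1ccccc1)C/C=C\[Si](C)(C)C | intermediate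
17 | (3S,15Z)-3-hydroxy-19-phenyl-3-[(2Z)-3-(trimethylsilyl)prop-2-en-1-yl]nonadec-15-enoic acid | OC(=O)C[C@](O)(CCCCCCCCCCC/C=C\CCCc1ccccc1)C/C=C\[Si](C)(C)C | intermediate
18 | (6S)-2,2-dimethyl-6-[(12Z)-16-phenylhexadec-12-en-1-yl]-6-[(2Z)-3-(trimethylsilyl)prop-2-en-1-yl]-1,3-dioxan-4-one | CC1(C)OC(=O)C[C@](CCCCCCCCCCC/C=C\CCCc2ccccc2)(C/C=C\[Si](C)(C)C)O1 | intermediate
19 | diisobutylaluminium hemiacetal of 18 (4-[(diisobutylalumanyl)oxy]-1,3-dioxane) | CC(C)C[Al](CC(C)C)OC1C[C@](CCCCCCCCCCC/C=C\CCCc2ccccc2)(C/C=C\[Si](C)(C)C)OC(C)(C)O1 | intermediate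
20 | (6S)-2,2-dimethyl-6-[(12Z)-16-phenylhexadec-12-en-1-yl]-6-[(2Z)-3-(trimethylsilyl)prop-2-en-1-yl]-1,3-dioxan-4-yl acetate (both C4 epimers) | CC(=O)OC1C[C@](CCCCCCCCCCC/C=C\CCCc2ccccc2)(C/C=C\[Si](C)(C)C)OC(C)(C)O1 | intermediate
21 | (6S)-2,2-dimethyl-6-[(12Z)-16-phenylhexadec-12-en-1-yl]-6-[(2Z)-3-(trimethylsilyl)prop-2-en-1-yl]-1,3-dioxan-4-ylium trifluoromethanesulfonate | CC1(C)O[C@@](CCCCCCCCCCC/C=C\CCCc2ccccc2)(C/C=C\[Si](C)(C)C)CC=[O+]1.[O-]S(=O)(=O)C(F)(F)F | intermediate
22 | (1S,5S)-3,3-dimethyl-1-[(12Z)-16-phenylhexadec-12-en-1-yl]-2,4-dioxabicyclo[3.3.1]non-6-ene | CC2(C)O[C@@H]1C=CC[C@@](O2)(CCCCCCCCCCC/C=C\CCCc3ccccc3)C1 | intermediate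
23 | (1S,5S)-5-[(12Z)-16-phenylhexadec-12-en-1-yl]cyclohex-2-ene-1,5-diol | O[C@@H]1C=CC[C@@](O)(CCCCCCCCCCC/C=C\CCCc2ccccc2)C1 | target

## Step count and risks

Total step count: 13. Longest linear sequence: 11 steps (steps 1, 2 and 5–13; equally steps 3, 4 and 5–13).

The three steps most likely to fail:

**Step 12.** After ionisation, loss of a proton from C6 (to the 4H-1,3-dioxin) or protodesilylation of the vinylsilane may outrun C1–C2 bond formation, because the axial methyl group of the ketal crowds the axial approach of the arm. The fallback closes the same bond without a tether and sets out from 15. Iododesilylation with retention (N-iodosuccinimide, (CF3)2CHOH, 0 °C) should give (3S,15Z)-3-[(2Z)-3-iodoprop-2-en-1-yl]-19-phenylnonadec-15-ene-1,3-diol F1. Oxidation of the primary alcohol to the aldehyde only (TEMPO, PhI(OAc)2, CH2Cl2) should give (3S,15Z)-3-hydroxy-3-[(2Z)-3-iodoprop-2-en-1-yl]-19-phenylnonadec-15-enal F2. An intramolecular Nozaki–Hiyama–Kishi reaction (CrCl2, NiCl2 (cat.), DMF, rt, high dilution) then forms C1–C2 and comes back to the route at 23. Since this closure has no bridge, the C1 epimer may accompany 23. The mixture would be converged by oxidation (MnO2, CH2Cl2) to (5S)-5-hydroxy-5-[(12Z)-16-phenylhexadec-12-en-1-yl]cyclohex-2-en-1-one F3 and Corey–Bakshi–Shibata reduction back to 23. The (R)-2-methyl-oxazaborolidine with catecholborane at −78 °C is proposed, on the expectation that it delivers hydride as it does to cyclohex-2-enone with the alkene as the large group.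

**Step 10.** The gem-dimethyl ketal has to close onto a fully substituted carbinol. Ring closure may stall at the open 2-methoxyprop-2-yl ester, or the tertiary β-hydroxy acid may dehydrate under the acid. The fallback changes the tether to an unsubstituted formaldehyde acetal and sets out from 17. Paraformaldehyde, camphorsulfonic acid (cat.) and 4 Å molecular sieves in CH2Cl2 should give (6S)-6-[(12Z)-16-phenylhexadec-12-en-1-yl]-6-[(2Z)-3-(trimethylsilyl)prop-2-en-1-yl]-1,3-dioxan-4-one F4. Reductive acetylation as in step 11 should give (6S)-6-[(12Z)-16-phenylhexadec-12-en-1-yl]-6-[(2Z)-3-(trimethylsilyl)prop-2-en-1-yl]-1,3-dioxan-4-yl acetate F5. Me3SiOTf as in step 12 should give (1S,5S)-1-[(12Z)-16-phenylhexadec-12-en-1-yl]-2,4-dioxabicyclo[3.3.1]non-6-ene F6. The methylene acetal would be opened with Me3SiOTf and 2,2′-bipyridyl in CH2Cl2 at 0 °C, then water, and the route is rejoined at 23.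

**Step 8.** Cis-to-trans isomerisation of the α-silyl vinylalane, or incomplete hydroalumination next to two aluminium alkoxides, would erode the (Z) geometry on which step 12 depends. The fallback replaces hydrometalation–protonolysis by a different reaction class, heterogeneous syn-hydrogenation. It sets out from 14 (H2, Pd on CaCO3 poisoned with Pb(OAc)2, quinoline, EtOAc, rt), comes back at 15 and makes no new compound.

Further compounds
F1 | step 12 | (3S,15Z)-3-[(2Z)-3-iodoprop-2-en-1-yl]-19-phenylnonadec-15-ene-1,3-diol | OCC[C@](O)(CCCCCCCCCCC/C=C\CCCc1ccccc1)C/C=C\I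
F2 | step 12 | (3S,15Z)-3-hydroxy-3-[(2Z)-3-iodoprop-2-en-1-yl]-19-phenylnonadec-15-enal | O=CC[C@](O)(CCCCCCCCCCC/C=C\CCCc1ccccc1)C/C=C\I
F3 | step 12 | (5S)-5-hydroxy-5-[(12Z)-16-phenylhexadec-12-en-1-yl]cyclohex-2-en-1-one | O=C1C=CC[C@@](O)(CCCCCCCCCCC/C=C\CCCc2ccccc2)C1
F4 | step 10 | (6S)-6-[(12Z)-16-phenylhexadec-12-en-1-yl]-6-[(2Z)-3-(trimethylsilyl)prop-2-en-1-yl]-1,3-dioxan-4-one | O=C1C[C@](CCCCCCCCCCC/C=C\CCCc2ccccc2)(C/C=C\[Si](C)(C)C)OCO1
F5 | step 10 | (6S)-6-[(12Z)-16-phenylhexadec-12-en-1-yl]-6-[(2Z)-3-(trimethylsilyl)prop-2-en-1-yl]-1,3-dioxan-4-yl acetate | CC(=O)OC1C[C@](CCCCCCCCCCC/C=C\CCCc2ccccc2)(C/C=C\[Si](C)(C)C)OCO1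
F6 | step 10 | (1S,5S)-1-[(12Z)-16-phenylhexadec-12-en-1-yl]-2,4-dioxabicyclo[3.3.1]non-6-ene | C2O[C@@H]1C=CC[C@@](O2)(CCCCCCCCCCC/C=C\CCCc3ccccc3)C1
F0 | step 8 | none | none
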